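Target leaves the catalyst one molecule per turn of a cycle, and the five flasks differ in their charge of free catalyst.

| flask | substrate | partner | protic impurity | free catalyst | time |
|---|---|---|---|---|---|
| epsilon | 0.050 M | 0.0550 M | 0.0100 M | 0.020 mM | 1.0 h |
| beta | 0.050 M | 0.0550 M | 0.0100 M | 0.040 mM | 1.0 h |
| delta | 0.050 M | 0.0550 M | 0.0100 M | 0.080 mM | 1.0 h |
| zeta | 0.050 M | 0.0550 M | 0.0100 M | 0.15 mM | 1.0 h |
| alpha | 0.050 M | 0.0550 M | 0.0100 M | 0.30 mM | 1.0 h |

    partner + free catalyst → catalyst intermediate A (k1 = 3100 /M/min)
    catalyst intermediate A → catalyst intermediate B (k2 = 130 /min)
    substrate + catalyst intermediate B → catalyst intermediate C (k3 = 380 /M/min)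
    catalyst intermediate C → free catalyst + target (k4 = 4.3 /min)
    2 partner → self-condensation product (k5 = 0.25 /M/min)
    partner + protic impurity → quenched reagent (k6 = 1.5 /M/min)

- where a step has two of a species, its rate is k times that concentration squared, and two are used at each turn
- "hardly changes" means that all values lie within two and a half points (for a concentration: within two and a half percent of the largest)
- run time (epsilon): 1.0 h

1. amount of target at the end, in percent of the substrate charged for epsilon, beta, delta, zeta, alpha, in this order
2. how the row runs (hardly changes / falls, then rises / rises all the way / falls all the way / rises, then falls)

I began with epsilon and its neighbour beta, which differ in catalyst charge. Free catalyst takes up partner and becomes catalyst intermediate A, which changes into catalyst intermediate B. That takes up substrate and becomes catalyst intermediate C, which releases target and free catalyst. One catalyst molecule waits at each station in turn, so I added the waits at the charged concentrations: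

wait for partner: 0.00587 min
wait for the change from A to B: 0.00769 min
wait for substrate: 0.0526 min
wait for release: 0.233 min
sum: 0.299 min

I called this sum the turn time: the time one catalyst molecule needs for one full cycle. Release is the longest wait, so it is the rate-limiting step, and catalyst intermediate C should be the resting state.

Catalyst charge times the hour over the turn time gave a first answer for epsilon of 4.02 mM of target, or 8.04 %. But substrate and partner fall during the hour, so I put that answer back in. I took the first target and the impurity charge off the partner charge, then let the remainder self-condense for the hour by that step's second-order law. I took the substrate down by the first target, and averaged the turn times at the start and the end: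

epsilon: [partner] at the end 0.0184 M, end turn time 0.315 min, mean 0.307 min, target 3.91 mM, or 7.82 %

beta: first target 8.03 mM, [partner] at the end 0.0175 M, end turn time 0.321 min, mean 0.310 min, target 7.74 mM, or 15.5 %

So in my reckoning beta ended with twice the target of epsilon, since the two mean turn times nearly matched. My reckoning stopped there: in alpha the same pace asked for 60.3 mM of target, more than the 0.050 M of substrate charged.

The forecast gave 7.7 %, 15.2 %, 29.5 %, 52 % and 69 %, a row that rises all the way, on the ground that “yield climbs nearly in proportion to catalyst while the partner lasts”. My two figures stood slightly above its first two.

The simulation gave 7.78 %, 15.4 %, 30.0 %, 52.6 % and 70.0 %, and the row rises all the way. In epsilon, the 3.89 mM of target on 0.020 mM of catalyst charged comes to one turn per 0.308 min on average over the hour, longer than the 0.299 min reckoned at the charged concentrations, and catalyst intermediate C held 73.2 % of the catalyst at 1.00 h. In alpha, the 35.0 mM of target corresponds, at the turn time of 0.299 min reckoned at the charged concentrations, to 34.9 min of turning, shorter than the 1.0 h allowed, and partner stood at 0 % of its charge at the end.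

The constants used here were drawn at random within sensible limits; the run is a simulation.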